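**Assumption:** the SMILES is read as fisetinidol-(4α→8)-6-methylcatechin: upper unit (rings A, B, C) 2R,3S,4S, i.e. 2,3-trans-3,4-trans; lower unit (rings D, E, F) 2R,3S. Flavan numbering is used for both units, and ring D positions are written C6(D) and C8(D).

## Retrosynthetic overview

1. Target ⇐ its hepta-O-benzyl ether by a final global hydrogenolysis; before that, the C6(D) methyl by bromination and Suzuki methylation (C8(D) is already occupied).
2. Upper C3–OH and C4–H ⇐ syn hydroboration–oxidation of a 4-aryl-flav-3-ene, anti to the 2-aryl group (gives 2,3-trans-3,4-trans).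
3. Key disconnection, interflavan C4–C8(D) ⇐ C–H alkynylation of tetra-O-benzylcatechin by a 1-iodoalkyne that acts on gold as an alkynyl cation (reversed-polarity acetylide) equivalent; ring C then closes by 6-endo hydroarylation in the same flask.
4. Iodoalkyne ⇐ terminal alkyne ⇐ enantioconvergent copper-catalysed propargylic etherification of a racemic propargylic acetate with 3-benzyloxyphenol (C2–O1 bond, sets C2) ⇐ 3,4-bis(benzyloxy)benzaldehyde + ethynylmagnesium bromide.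
5. Ring order: rings D, E, F come intact from (+)-catechin; rings A and B are bought as arenes; ring C is the only ring that is made.

## Route

Step 1
Reactants: 1 3,4-bis(benzyloxy)benzaldehyde; 2 ethynylmagnesium bromide
Product: 4 rac-1-[3,4-bis(benzyloxy)phenyl]prop-2-yn-1-yl acetate, via bromomagnesium propargylic alkoxide 3 (not isolated)
Conditions: 2 (1.3 equiv), THF, 0 °C, 1 h; then Ac2O (2 equiv), 0 °C → rt
Reagents that add atoms: acetic anhydride, CC(=O)OC(C)=O
Why: Grignard 1,2-addition of the acetylide to the aldehyde and in-flask O-acetylation of the magnesium alkoxide give the propargylic ester; the new centre is left racemic because step 2 is enantioconvergent.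

Step 2
Reactants: 4 rac-1-[3,4-bis(benzyloxy)phenyl]prop-2-yn-1-yl acetate; 5 3-(benzyloxy)phenol
Product: 6 (S)-1-(benzyloxy)-3-({1-[3,4-bis(benzyloxy)phenyl]prop-2-yn-1-yl}oxy)benzene
Conditions: Cu(OTf)2 (5 mol%), 2,6-bis[(4R)-4-phenyl-4,5-dihydrooxazol-2-yl]pyridine (6 mol%), i-Pr2NEt (1.2 equiv), MeCN, −20 °C
Reagents that add atoms: none
Why: Copper-catalysed asymmetric propargylic etherification: the copper acetylide of 4 loses acetate to a planar copper allenylidene and the pybox-bound metal directs attack of the phenol oxygen on the γ-carbon to one face, so both enantiomers of 4 converge on the S ether, whose centre becomes C2 of ring C (if the first run gives the R ether, the mirror-image ligand is used).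

Step 3
Reactants: 6 (S)-1-(benzyloxy)-3-({1-[3,4-bis(benzyloxy)phenyl]prop-2-yn-1-yl}oxy)benzene
Product: 7 (R)-1-(benzyloxy)-3-({1-[3,4-bis(benzyloxy)phenyl]-3-iodoprop-2-yn-1-yl}oxy)benzene
Conditions: NIS (1.1 equiv), AgNO3 (10 mol%), acetone, rt, dark
Reagents that add atoms: N-iodosuccinimide, O=C1CCC(=O)N1I
Why: Silver-catalysed electrophilic iodination of the terminal alkyne turns the acetylide carbon into a C(sp)–I electrophile without touching the propargylic centre, whose descriptor becomes R only because iodoethynyl outranks aryl.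

Step 4
Reactants: 8 (+)-catechin
Product: 9 (2R,3S)-5,7-bis(benzyloxy)-2-[3,4-bis(benzyloxy)phenyl]chroman-3-ol
Conditions: BnBr (4.4 equiv), K2CO3 (5 equiv), DMF, 0 °C → rt, N2
Reagents that add atoms: benzyl bromide, BrCc1ccccc1
Why: Williamson etherification of the four phenols; the secondary C3 alcohol is not deprotonated by K2CO3, and the weak base at room temperature leaves C2 and C3 of catechin unchanged.

Step 5
Reactants: 7 (R)-1-(benzyloxy)-3-({1-[3,4-bis(benzyloxy)phenyl]-3-iodoprop-2-yn-1-yl}oxy)benzene; 9 (2R,3S)-5,7-bis(benzyloxy)-2-[3,4-bis(benzyloxy)phenyl]chroman-3-ol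
Product: 11 (2R,3S)-5,7-bis(benzyloxy)-8-{(2S)-7-(benzyloxy)-2-[3,4-bis(benzyloxy)phenyl]-2H-chromen-4-yl}-2-[3,4-bis(benzyloxy)phenyl]chroman-3-ol, via C8-alkynylated catechin ether 10 (not isolated)
Conditions: AuCl[P(1-Ad)2(C6H4-2-NMe2)] (5 mol%; Ad = adamantyl), AgOTf (1.1 equiv), K3PO4 (1.0 equiv), 9 (1.5 equiv), 1,2-dichloroethane, 7 added over 2 h at 0 °C; then 40 °C
Reagents that add atoms: none
Why: Proposed new method: the C(sp)–I bond of 7 adds oxidatively to the cationic (P,N)-ligated monovalent gold to give an electrophilic alkynyl complex of trivalent gold, so the alkyne terminus (normally an acetylide nucleophile) is delivered as an alkynyl cation equivalent to the nucleophilic C8(D)–H (SEAr auration after iodide abstraction by AgOTf, then C(sp2)–C(sp) reductive elimination), and once 7 is consumed the regenerated cationic monovalent gold acts as a π-acid for 6-endo-dig hydroarylation of 10 by the ring A carbon para to OBn, closing ring C without touching C2; the closest known reactions are the (P,N)-gold-catalysed C–H arylation of 1,3,5-trimethoxybenzene with aryl iodides, the gold-catalysed alkynylation of trimethoxybenzenes with silyl ethynylbenziodoxolones, and the gold-catalysed cyclisation of aryl propargyl ethers to 2H-chromenes.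

Step 6
Reactants: 11 (2R,3S)-5,7-bis(benzyloxy)-8-{(2S)-7-(benzyloxy)-2-[3,4-bis(benzyloxy)phenyl]-2H-chromen-4-yl}-2-[3,4-bis(benzyloxy)phenyl]chroman-3-ol
Product: 13 (2R,3S,4S)-7-(benzyloxy)-2-[3,4-bis(benzyloxy)phenyl]-4-{(2R,3S)-5,7-bis(benzyloxy)-2-[3,4-bis(benzyloxy)phenyl]-3-hydroxychroman-8-yl}chroman-3-ol, via C3 alkylborane 12 (not isolated)
Conditions: BH3·THF (4 equiv), THF, 0 °C → rt; then 3 M NaOH, 30% H2O2, 0 °C
Reagents that add atoms: hydrogen peroxide, OO (oxygen of the new C3 hydroxyl); borane–tetrahydrofuran, B.C1CCOC1 (boron of intermediate 12 only; it leaves only hydrogen at C4 in 13)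
Why: Brown hydroboration–oxidation: BH3 adds syn across C3=C4 with boron on the less substituted C3 and hydrogen on the doubly benzylic C4, from the face anti to the 2-aryl group, and oxidation with retention gives the 2,3-trans-3,4-trans (3S,4S) alcohol; C2 is unchanged in space and becomes R only because C3 now outranks the aryl group.

Step 7
Reactants: 13 (2R,3S,4S)-7-(benzyloxy)-2-[3,4-bis(benzyloxy)phenyl]-4-{(2R,3S)-5,7-bis(benzyloxy)-2-[3,4-bis(benzyloxy)phenyl]-3-hydroxychroman-8-yl}chroman-3-ol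
Product: 14 (2R,3S,4S)-7-(benzyloxy)-2-[3,4-bis(benzyloxy)phenyl]-4-{(2R,3S)-5,7-bis(benzyloxy)-2-[3,4-bis(benzyloxy)phenyl]-6-bromo-3-hydroxychroman-8-yl}chroman-3-ol
Conditions: NBS (1.0 equiv), CH2Cl2, −78 → −30 °C
Reagents that add atoms: N-bromosuccinimide, O=C1CCC(=O)N1Br
Why: Electrophilic aromatic bromination: C6(D) is the only free position activated by three oxygen donors (two ortho, one para), so one equivalent of NBS at low temperature brominates it before ring A (two donors) or the catechol rings.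

Step 8
Reactants: 14 (2R,3S,4S)-7-(benzyloxy)-2-[3,4-bis(benzyloxy)phenyl]-4-{(2R,3S)-5,7-bis(benzyloxy)-2-[3,4-bis(benzyloxy)phenyl]-6-bromo-3-hydroxychroman-8-yl}chroman-3-ol
Product: 15 (2R,3S,4S)-7-(benzyloxy)-2-[3,4-bis(benzyloxy)phenyl]-4-{(2R,3S)-5,7-bis(benzyloxy)-2-[3,4-bis(benzyloxy)phenyl]-3-hydroxy-6-methylchroman-8-yl}chroman-3-ol
Conditions: MeB(OH)2 (3 equiv), Pd(OAc)2 (5 mol%), SPhos (10 mol%), K3PO4 (3 equiv), toluene/H2O (10:1), 90 °C
Reagents that add atoms: methylboronic acid, CB(O)O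
Why: Suzuki–Miyaura methylation: the biaryl dialkylphosphine ligand allows oxidative addition and transmetalation at the bromide flanked by two benzyloxy groups, and no stereocentre is involved.

Step 9
Reactants: 15 (2R,3S,4S)-7-(benzyloxy)-2-[3,4-bis(benzyloxy)phenyl]-4-{(2R,3S)-5,7-bis(benzyloxy)-2-[3,4-bis(benzyloxy)phenyl]-3-hydroxy-6-methylchroman-8-yl}chroman-3-ol
Product: 16 (2R,3S,4S)-2-(3,4-dihydroxyphenyl)-4-[(2R,3S)-2-(3,4-dihydroxyphenyl)-3,5,7-trihydroxy-6-methylchroman-8-yl]chroman-3,7-diol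
Conditions: H2 (1 atm), Pd(OH)2/C (20 wt%), THF/MeOH/H2O, rt
Reagents that add atoms: none
Why: Catalytic hydrogenolysis of the seven benzyl aryl ethers; the interflavan C4–C8(D) bond, the C-methyl group and the cyclic benzylic C2–O1 bonds of rings C and F are not cleaved under neutral conditions at room temperature, so all five stereocentres are retained.

## Compound list

1 | 3,4-bis(benzyloxy)benzaldehyde | O=Cc1ccc(OCc2ccccc2)c(OCc2ccccc2)c1 | starting material
2 | ethynylmagnesium bromide | C#C[Mg]Br | starting material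
3 | bromomagnesium 1-[3,4-bis(benzyloxy)phenyl]prop-2-yn-1-olate (racemic) | C#CC(O[Mg]Br)c1ccc(OCc2ccccc2)c(OCc2ccccc2)c1 | intermediate
4 | rac-1-[3,4-bis(benzyloxy)phenyl]prop-2-yn-1-yl acetate | C#CC(OC(C)=O)c1ccc(OCc2ccccc2)c(OCc2ccccc2)c1 | intermediate
5 | 3-(benzyloxy)phenol | Oc1cccc(OCc2ccccc2)c1 | starting material
6 | (S)-1-(benzyloxy)-3-({1-[3,4-bis(benzyloxy)phenyl]prop-2-yn-1-yl}oxy)benzene | C#C[C@H](Oc1cccc(OCc2ccccc2)c1)c1ccc(OCc2ccccc2)c(OCc2ccccc2)c1 | intermediate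
7 | (R)-1-(benzyloxy)-3-({1-[3,4-bis(benzyloxy)phenyl]-3-iodoprop-2-yn-1-yl}oxy)benzene (same spatial arrangement as 6) | IC#C[C@H](Oc1cccc(OCc2ccccc2)c1)c1ccc(OCc2ccccc2)c(OCc2ccccc2)c1 | intermediate
8 | (+)-catechin, (2R,3S)-2-(3,4-dihydroxyphenyl)chroman-3,5,7-triol | O[C@H]1Cc2c(O)cc(O)cc2O[C@@H]1c1ccc(O)c(O)c1 | starting material
9 | 5,7,3',4'-tetra-O-benzyl-(+)-catechin, (2R,3S)-5,7-bis(benzyloxy)-2-[3,4-bis(benzyloxy)phenyl]chroman-3-ol | O[C@H]1Cc2c(OCc3ccccc3)cc(OCc3ccccc3)cc2O[C@@H]1c1ccc(OCc2ccccc2)c(OCc2ccccc2)c1 | intermediate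
10 | (2R,3S)-5,7-bis(benzyloxy)-8-{(3R)-3-[3-(benzyloxy)phenoxy]-3-[3,4-bis(benzyloxy)phenyl]prop-1-yn-1-yl}-2-[3,4-bis(benzyloxy)phenyl]chroman-3-ol | c1c(OCc5ccccc5)c2c(c(C#C[C@H](Oc3cccc(OCc5ccccc5)c3)c3ccc(OCc5ccccc5)c(OCc5ccccc5)c3)c1OCc1ccccc1)O[C@H](c1ccc(OCc3ccccc3)c(OCc3ccccc3)c1)[C@@H](O)C2 | intermediate
11 | (2R,3S)-5,7-bis(benzyloxy)-8-{(2S)-7-(benzyloxy)-2-[3,4-bis(benzyloxy)phenyl]-2H-chromen-4-yl}-2-[3,4-bis(benzyloxy)phenyl]chroman-3-ol | c1c(OCc5ccccc5)c2c(c(C3=C[C@@H](c4ccc(OCc5ccccc5)c(OCc5ccccc5)c4)Oc4cc(OCc5ccccc5)ccc34)c1OCc1ccccc1)O[C@H](c1ccc(OCc3ccccc3)c(OCc3ccccc3)c1)[C@@H](O)C2 | intermediate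
12 | C3-dihydroboryl adduct of 11, drawn as the monoalkylborane (boron at C3 and the new hydrogen at C4 both on the face anti to the 2-aryl group; ring F oxygen carried as O–BH2) | c1c(OCc5ccccc5)c2c(c([C@@H]3c4ccc(OCc5ccccc5)cc4O[C@H](c4ccc(OCc5ccccc5)c(OCc5ccccc5)c4)[C@H]3B)c1OCc1ccccc1)O[C@H](c1ccc(OCc3ccccc3)c(OCc3ccccc3)c1)[C@@H](OB)C2 | intermediate
13 | (2R,3S,4S)-7-(benzyloxy)-2-[3,4-bis(benzyloxy)phenyl]-4-{(2R,3S)-5,7-bis(benzyloxy)-2-[3,4-bis(benzyloxy)phenyl]-3-hydroxychroman-8-yl}chroman-3-ol | c1c(OCc5ccccc5)c2c(c([C@@H]3c4ccc(OCc5ccccc5)cc4O[C@H](c4ccc(OCc5ccccc5)c(OCc5ccccc5)c4)[C@H]3O)c1OCc1ccccc1)O[C@H](c1ccc(OCc3ccccc3)c(OCc3ccccc3)c1)[C@@H](O)C2 | intermediate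
14 | 6-bromo (ring D) derivative of 13 | Brc1c(OCc5ccccc5)c2c(c([C@@H]3c4ccc(OCc5ccccc5)cc4O[C@H](c4ccc(OCc5ccccc5)c(OCc5ccccc5)c4)[C@H]3O)c1OCc1ccccc1)O[C@H](c1ccc(OCc3ccccc3)c(OCc3ccccc3)c1)[C@@H](O)C2 | intermediate
15 | 6-methyl (ring D) derivative of 13, hepta-O-benzyl ether of the target | Cc1c(OCc5ccccc5)c2c(c([C@@H]3c4ccc(OCc5ccccc5)cc4O[C@H](c4ccc(OCc5ccccc5)c(OCc5ccccc5)c4)[C@H]3O)c1OCc1ccccc1)O[C@H](c1ccc(OCc3ccccc3)c(OCc3ccccc3)c1)[C@@H](O)C2 | intermediate
16 | (2R,3S,4S)-2-(3,4-dihydroxyphenyl)-4-[(2R,3S)-2-(3,4-dihydroxyphenyl)-3,5,7-trihydroxy-6-methylchroman-8-yl]chroman-3,7-diol | Cc1c(O)c2c(c([C@@H]3c4ccc(O)cc4O[C@H](c4ccc(O)c(O)c4)[C@H]3O)c1O)O[C@H](c1ccc(O)c(O)c1)[C@@H](O)C2 | target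

## Step count and risks

Total step count: 9. Longest linear sequence: 8 steps (1, 2, 3, 5, 6, 7, 8, 9).

**Step 5 (gold-mediated C–H alkynylation and ring closure).** The iodoalkyne may cyclise first, with iodine migration, or ring D may react at C6 as well as C8. The fallback makes the C4–C8(D) bond by conventional cross-coupling. It sets out from 9, which is iodinated at C8 (NIS, CH2Cl2, −20 °C) to (2R,3S)-5,7-bis(benzyloxy)-2-[3,4-bis(benzyloxy)phenyl]-8-iodochroman-3-ol F1. Copper-free Sonogashira coupling of F1 with terminal alkyne 6 (PdCl2(MeCN)2, XPhos, Cs2CO3, MeCN, 60 °C) gives 10, which is now isolated. Au(NTf2)(PPh3) (2 mol%, CH2Cl2, rt) cyclises 10, and the route is rejoined at 11; step 3 is then not needed.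

**Step 2 (copper-catalysed etherification).** The electron-rich phenol may be C-alkylated instead of O-alkylated, or the ee may be low. The fallback sets out from 1 and comes back at 6. Enantioselective zinc-mediated addition of trimethylsilylacetylene to 1 (Me2Zn, the ProPhenol antipode that gives the S alcohol, toluene, 0 °C) gives (S)-1-[3,4-bis(benzyloxy)phenyl]-3-(trimethylsilyl)prop-2-yn-1-ol F2. Mitsunobu etherification with 5 (PPh3, DIAD, THF, −20 °C) inverts the centre and gives (R)-1-(benzyloxy)-3-({1-[3,4-bis(benzyloxy)phenyl]-3-(trimethylsilyl)prop-2-yn-1-yl}oxy)benzene F3. K2CO3 in MeOH removes the silyl group and gives 6.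

**Step 6 (hydroboration of the hindered 4-aryl-flav-3-ene).** Addition may be slow, or the β-aryloxy borane may eliminate with opening of ring C. The fallback sets the same two centres by anti opening of an epoxide. It sets out from 6 and 9 and comes back at 13. Au(NTf2)(PPh3)-catalysed 6-endo hydroarylation of 6 gives (S)-7-(benzyloxy)-2-[3,4-bis(benzyloxy)phenyl]-2H-chromene F4. Dimethyldioxirane (acetone, −40 °C) epoxidises the face anti to the 2-aryl group and gives (2R,3S,4S)-7-(benzyloxy)-2-[3,4-bis(benzyloxy)phenyl]-3,4-epoxychroman F5. F5 is opened in the same flask at the benzylic C4 by C8(D) of 9 (BF3·OEt2 cat., CH2Cl2, −78 °C) with inversion, which gives 13 directly.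

## Further compounds

F1 | step 5 | (2R,3S)-5,7-bis(benzyloxy)-2-[3,4-bis(benzyloxy)phenyl]-8-iodochroman-3-ol | c1c(OCc5ccccc5)c2c(c(I)c1OCc1ccccc1)O[C@H](c1ccc(OCc3ccccc3)c(OCc3ccccc3)c1)[C@@H](O)C2
F2 | step 2 | (S)-1-[3,4-bis(benzyloxy)phenyl]-3-(trimethylsilyl)prop-2-yn-1-ol | C[Si](C)(C)C#C[C@@H](O)c1ccc(OCc2ccccc2)c(OCc2ccccc2)c1
F3 | step 2 | (R)-1-(benzyloxy)-3-({1-[3,4-bis(benzyloxy)phenyl]-3-(trimethylsilyl)prop-2-yn-1-yl}oxy)benzene | C[Si](C)(C)C#C[C@H](Oc1cccc(OCc2ccccc2)c1)c1ccc(OCc2ccccc2)c(OCc2ccccc2)c1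
F4 | step 6 | (S)-7-(benzyloxy)-2-[3,4-bis(benzyloxy)phenyl]-2H-chromene | C1=C[C@@H](c2ccc(OCc3ccccc3)c(OCc3ccccc3)c2)Oc2cc(OCc3ccccc3)ccc12
F5 | step 6 | (2R,3S,4S)-7-(benzyloxy)-2-[3,4-bis(benzyloxy)phenyl]-3,4-epoxychroman (epoxide oxygen anti to the 2-aryl group) | [C@H]12O[C@H]1c1ccc(OCc3ccccc3)cc1O[C@@H]2c1ccc(OCc2ccccc2)c(OCc2ccccc2)c1
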